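**Plan**

- Retrosynthesis: the C6–C6' biaryl bond is cut first (Suzuki–Miyaura), giving two 6-functionalised flavan-3,4-diol monomers that differ only at C4; both are traced to one 6-bromo monomer.
- In that monomer, ring C is cut at C3–C4. The two vicinal carbinol carbons (C4 benzylic on ring A, C3 next to the C2 aryl-ether carbon) are the retron of an intramolecular pinacol coupling of a salicylaldehyde-ether dialdehyde. The O1–C2 ether is then cut to a brominated salicylaldehyde and an (S)-4-hydroxymandelate.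
- Forward: ring A block (benzylation, bromination), then the O1–C2 ether (Mitsunobu), then the dialdehyde; SmI2 pinacol closes ring C; C3 is inverted to give the 2,3-cis-3,4-trans monomer; C4 oxidation/reduction gives the all-cis monomer; borylation, Suzuki coupling, hydrogenolysis.
- Stereochemistry: C2 (both units) comes from (S)-mandelate by Mitsunobu inversion. C4 of the 3,4-trans unit comes from the pinacol step (cis-diol, anti to the C2 aryl group). C3 (both units) is set by SN2 inversion. C4 of the all-cis unit is set by hydride addition anti to the axial C3 hydroxyl.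

Key step: step 7

Assumption: the single (S)-enantiomer of 4-hydroxymandelic acid is purchasable (otherwise the inexpensive racemate is resolved first).

**Route**

Step 1
Reactants: 1 2,3,4-trihydroxybenzaldehyde
Product: 2 3,4-bis(benzyloxy)-2-hydroxybenzaldehyde
Conditions: BnBr (2.1 equiv), K2CO3 (2.2 equiv), DMF, 0 °C to rt
Reagents that add atoms: benzyl bromide, BrCc1ccccc1
Why: Williamson etherification; the 2-OH is hydrogen-bonded to the formyl group and is the least nucleophilic phenoxide, so two equivalents of benzyl bromide should cap O3 and O4 only.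

Step 2
Reactants: 2 3,4-bis(benzyloxy)-2-hydroxybenzaldehyde
Product: 3 3,4-bis(benzyloxy)-5-bromo-2-hydroxybenzaldehyde
Conditions: NBS (1.0 equiv), MeCN, 0 °C
Reagents that add atoms: N-bromosuccinimide, O=C1CCC(=O)N1Br
Why: Electrophilic aromatic bromination should go para to the free phenol (C5), the open position activated by both the OH and the 4-benzyloxy group; this bromine becomes the C6 handle for the biaryl bond.

Step 3
Reactants: 4 (S)-4-hydroxymandelic acid
Product: 5 benzyl (2S)-2-[4-(benzyloxy)phenyl]-2-hydroxyacetate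
Conditions: BnBr (2.1 equiv), K2CO3 (2.2 equiv), DMF, rt
Reagents that add atoms: benzyl bromide, BrCc1ccccc1
Why: Carbonate-mediated O-alkylation (carboxylate and phenoxide alkylation) should leave the much less acidic secondary hydroxyl free and does not touch the stereocentre.

Step 4
Reactants: 3 3,4-bis(benzyloxy)-5-bromo-2-hydroxybenzaldehyde; 5 benzyl (2S)-2-[4-(benzyloxy)phenyl]-2-hydroxyacetate
Product: 6 benzyl (2R)-2-[4-(benzyloxy)phenyl]-2-[2,3-bis(benzyloxy)-4-bromo-6-formylphenoxy]acetate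
Conditions: PPh3, DIAD, THF, 0 °C to rt
Reagents that add atoms: none
Why: Mitsunobu etherification; the acidic salicylaldehyde-type phenol displaces the activated mandelate hydroxyl by SN2 with inversion (the ester group disfavours ionisation), which sets the future C2 as R.

Step 5
Reactants: 6 benzyl (2R)-2-[4-(benzyloxy)phenyl]-2-[2,3-bis(benzyloxy)-4-bromo-6-formylphenoxy]acetate
Product: 7 (2R)-2-[4-(benzyloxy)phenyl]-2-[2,3-bis(benzyloxy)-4-bromo-6-(hydroxymethyl)phenoxy]ethan-1-ol
Conditions: LiBH4, THF, 0 °C to rt; aq. NH4Cl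
Reagents that add atoms: none
Why: Borohydride reduction of ester and aldehyde to the diol under nearly neutral conditions should not epimerise the α-aryloxy centre; the aryl bromide and benzyl ethers are inert.

Step 6
Reactants: 7 (2R)-2-[4-(benzyloxy)phenyl]-2-[2,3-bis(benzyloxy)-4-bromo-6-(hydroxymethyl)phenoxy]ethan-1-ol
Product: 8 3,4-bis(benzyloxy)-2-{(1R)-1-[4-(benzyloxy)phenyl]-2-oxoethoxy}-5-bromobenzaldehyde
Conditions: Dess–Martin periodinane (2.4 equiv), CH2Cl2, 0 °C to rt; crude product used at once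
Reagents that add atoms: none
Why: Dess–Martin oxidation is fast, non-basic and stops at the aldehyde, which should keep the enolisable α-aryl-α-aryloxy aldehyde configurationally intact.

Step 7
Reactants: 8 3,4-bis(benzyloxy)-2-{(1R)-1-[4-(benzyloxy)phenyl]-2-oxoethoxy}-5-bromobenzaldehyde
Product: 9 (2R,3S,4S)-7,8-bis(benzyloxy)-2-[4-(benzyloxy)phenyl]-6-bromochromane-3,4-diol
Conditions: SmI2 (2.5 equiv, 0.1 M in THF), t-BuOH, THF, −78 °C, 8 added slowly (final ca. 5 mM); then aq. NH4Cl
Reagents that add atoms: none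
Why: SmI2-mediated pinacol cyclisation: single-electron transfer to the conjugated, more easily reduced aryl aldehyde gives a trivalent-samarium ketyl at C4, whose carbon adds to the samarium-bound C3 aldehyde, and a second electron transfer and protonation give the diol. The closest known reaction type is the SmI2 pinacol cyclisation of 1,6-dialdehydes to cis-cyclohexane-1,2-diols used for cyclitols. Ring C closes in a 6-exo-trig mode by formation of the C3–C4 bond. C3 and C4 are controlled by one samarium bridging both oxygens (3,4-cis) and by C2: the aryl group sits pseudo-equatorial and anti to the forming bond (Felkin–Anh) and the C3 oxygen turns away from the C2–O1 dipole, so the diol should form trans to the aryl group, (3S,4S). The step needs ketyl formation at the aryl aldehyde only (a ketyl at C3 would expel the α-aryloxide), an intact C–Br bond and C2 centre, and ring closure before intermolecular coupling; the easier reduction of the conjugated aldehyde, the absence of HMPA, −78 °C, the non-basic medium and slow addition at high dilution secure these.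

Step 8
Reactants: 9 (2R,3S,4S)-7,8-bis(benzyloxy)-2-[4-(benzyloxy)phenyl]-6-bromochromane-3,4-diol
Product: 11 (2R)-7,8-bis(benzyloxy)-2-[4-(benzyloxy)phenyl]-6-bromo-3-hydroxychroman-4-yl acetate (configuration of 9; acetate on O4), via cyclic methyl orthoacetate 10 (not isolated)
Conditions: MeC(OMe)3, PPTS (cat.), CH2Cl2, rt; then AcOH/H2O (4:1), 0 °C
Reagents that add atoms: trimethyl orthoacetate, CC(OC)(OC)OC; water, O
Why: Acid-catalysed orthoester exchange on the cis-diol, then stereoelectronically controlled hydrolysis of the cyclic orthoester, should release the equatorial O3 hydroxyl and leave the ester on the pseudo-axial benzylic O4, which differentiates the two hydroxyls in one operation.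

Step 9
Reactants: 11 (2R)-7,8-bis(benzyloxy)-2-[4-(benzyloxy)phenyl]-6-bromo-3-hydroxychroman-4-yl acetate
Product: 13 (2R,3R,4S)-7,8-bis(benzyloxy)-2-[4-(benzyloxy)phenyl]-6-bromochromane-3,4-diol, via 3-O-(4-nitrobenzoyl) 4-O-acetyl diester 12 (not isolated)
Conditions: 4-O2NC6H4CO2H, PPh3, DIAD, toluene, 0 °C to rt; then K2CO3 (cat.), MeOH/THF, rt
Reagents that add atoms: 4-nitrobenzoic acid, O=C(O)c1ccc(cc1)[N+](=O)[O-]
Why: Mitsunobu inversion (4-nitrobenzoic acid variant for hindered secondary alcohols); SN2 attack of the carboxylate at C3 from the face of the aryl group, with the cis-4-acetate unable to participate, inverts C3 to R (2,3-cis), and methanolysis then removes both esters without touching C4.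

Step 10
Reactants: 13 (2R,3R,4S)-7,8-bis(benzyloxy)-2-[4-(benzyloxy)phenyl]-6-bromochromane-3,4-diol
Product: 14 (2R,3S)-7,8-bis(benzyloxy)-2-[4-(benzyloxy)phenyl]-6-bromo-3-hydroxychroman-4-one (3-OH cis to the 2-aryl group)
Conditions: MnO2 (activated, excess), CH2Cl2, rt
Reagents that add atoms: none
Why: MnO2 oxidises only the electron-rich benzylic C4 alcohol, and its neutral conditions should avoid epimerisation of the 2,3-cis α-hydroxy ketone at C3.

Step 11
Reactants: 14 (2R,3S)-7,8-bis(benzyloxy)-2-[4-(benzyloxy)phenyl]-6-bromo-3-hydroxychroman-4-one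
Product: 15 (2R,3R,4R)-7,8-bis(benzyloxy)-2-[4-(benzyloxy)phenyl]-6-bromochromane-3,4-diol (all-cis)
Conditions: NaBH4, CeCl3·7H2O, MeOH/THF, −78 °C
Reagents that add atoms: none
Why: Luche-type borohydride reduction; hydride should add to C4=O from the face anti to the axial C3 hydroxyl and the C2 aryl group (axial attack on the half-chair), which sets C4 as R and gives the all-cis diol, while the cold non-basic medium keeps C3 from epimerising.

Step 12
Reactants: 13 (2R,3R,4S)-7,8-bis(benzyloxy)-2-[4-(benzyloxy)phenyl]-6-bromochromane-3,4-diol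
Product: 16 (2R,3R,4S)-7,8-bis(benzyloxy)-2-[4-(benzyloxy)phenyl]-6-(4,4,5,5-tetramethyl-1,3,2-dioxaborolan-2-yl)chromane-3,4-diol
Conditions: B2pin2, Pd(dppf)Cl2 (5 mol %), KOAc, 1,4-dioxane, 85 °C
Reagents that add atoms: bis(pinacolato)diboron, CC1(C)OB(OC1(C)C)B1OC(C)(C)C(C)(C)O1
Why: Miyaura borylation of the aryl bromide; the trans-diaxial diol cannot chelate boron and free alcohols are tolerated under the acetate-base conditions.

Step 13
Reactants: 16 (2R,3R,4S)-7,8-bis(benzyloxy)-2-[4-(benzyloxy)phenyl]-6-(4,4,5,5-tetramethyl-1,3,2-dioxaborolan-2-yl)chromane-3,4-diol; 15 (2R,3R,4R)-7,8-bis(benzyloxy)-2-[4-(benzyloxy)phenyl]-6-bromochromane-3,4-diol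
Product: 17 (2R,2'R,3R,3'R,4R,4'S)-7,7',8,8'-tetrakis(benzyloxy)-2,2'-bis[4-(benzyloxy)phenyl]-[6,6'-bichromane]-3,3',4,4'-tetrol
Conditions: Pd(OAc)2 (5 mol %), SPhos (10 mol %), K3PO4, toluene/H2O, 60 °C
Reagents that add atoms: none
Why: Suzuki–Miyaura coupling with a bulky electron-rich biarylphosphine should join the two mono-ortho-substituted, electron-rich partners at C6 and C6'; the 2,2'-dioxygenated biaryl has no stable axis, so no new stereo element arises.

Step 14
Reactants: 17 (2R,2'R,3R,3'R,4R,4'S)-7,7',8,8'-tetrakis(benzyloxy)-2,2'-bis[4-(benzyloxy)phenyl]-[6,6'-bichromane]-3,3',4,4'-tetrol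
Product: 18 (2R,2'R,3R,3'R,4R,4'S)-2,2'-bis(4-hydroxyphenyl)-[6,6'-bichromane]-3,3',4,4',7,7',8,8'-octol
Conditions: H2 (1 atm), Pd(OH)2/C, THF/MeOH, rt
Reagents that add atoms: none
Why: Hydrogenolysis of the six aryl benzyl ethers under neutral conditions, which should be much faster than cleavage of the secondary benzylic C4–OH and C2–O1 bonds; the acid-free work-up avoids epimerisation at C4.

**Compound list**

1 | 2,3,4-trihydroxybenzaldehyde | O=Cc1ccc(O)c(O)c1O | starting material
2 | 3,4-bis(benzyloxy)-2-hydroxybenzaldehyde | O=Cc1ccc(OCc2ccccc2)c(OCc2ccccc2)c1O | intermediate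
3 | 3,4-bis(benzyloxy)-5-bromo-2-hydroxybenzaldehyde | O=Cc1cc(Br)c(OCc2ccccc2)c(OCc2ccccc2)c1O | intermediate
4 | (S)-4-hydroxymandelic acid, (2S)-2-hydroxy-2-(4-hydroxyphenyl)acetic acid | O[C@H](C(=O)O)c1ccc(O)cc1 | starting material
5 | benzyl (2S)-2-[4-(benzyloxy)phenyl]-2-hydroxyacetate | O[C@H](C(=O)OCc1ccccc1)c1ccc(OCc2ccccc2)cc1 | intermediate
6 | benzyl (2R)-2-[4-(benzyloxy)phenyl]-2-[2,3-bis(benzyloxy)-4-bromo-6-formylphenoxy]acetate | O=Cc1cc(Br)c(OCc2ccccc2)c(OCc2ccccc2)c1O[C@@H](C(=O)OCc1ccccc1)c1ccc(OCc2ccccc2)cc1 | intermediate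
7 | (2R)-2-[4-(benzyloxy)phenyl]-2-[2,3-bis(benzyloxy)-4-bromo-6-(hydroxymethyl)phenoxy]ethan-1-ol | OCc1cc(Br)c(OCc2ccccc2)c(OCc2ccccc2)c1O[C@@H](CO)c1ccc(OCc2ccccc2)cc1 | intermediate
8 | 3,4-bis(benzyloxy)-2-{(1R)-1-[4-(benzyloxy)phenyl]-2-oxoethoxy}-5-bromobenzaldehyde | O=Cc1cc(Br)c(OCc2ccccc2)c(OCc2ccccc2)c1O[C@@H](C=O)c1ccc(OCc2ccccc2)cc1 | intermediate
9 | (2R,3S,4S)-7,8-bis(benzyloxy)-2-[4-(benzyloxy)phenyl]-6-bromochromane-3,4-diol (3-OH and 4-OH cis to each other, both trans to the 2-aryl group) | O(Cc1ccccc1)c1ccc(cc1)[C@H]1Oc2c(cc(Br)c(OCc3ccccc3)c2OCc2ccccc2)[C@H](O)[C@@H]1O | intermediate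
10 | 3,4-O-(1-methoxyethylidene) derivative of 9 (cyclic methyl orthoacetate, ring stereocentres as in 9, orthoester carbon unspecified) | O(Cc1ccccc1)c1ccc(cc1)[C@H]1Oc2c(cc(Br)c(OCc3ccccc3)c2OCc2ccccc2)[C@@H]2OC(C)(OC)O[C@H]12 | intermediate
11 | (2R)-7,8-bis(benzyloxy)-2-[4-(benzyloxy)phenyl]-6-bromo-3-hydroxychroman-4-yl acetate (4-O-acetate of 9; 3-OH and 4-OAc both trans to the 2-aryl group) | O(Cc1ccccc1)c1ccc(cc1)[C@H]1Oc2c(cc(Br)c(OCc3ccccc3)c2OCc2ccccc2)[C@H](OC(C)=O)[C@@H]1O | intermediate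
12 | (2R)-4-acetoxy-7,8-bis(benzyloxy)-2-[4-(benzyloxy)phenyl]-6-bromochroman-3-yl 4-nitrobenzoate (O3 cis and O4 trans to the 2-aryl group) | O(Cc1ccccc1)c1ccc(cc1)[C@H]1Oc2c(cc(Br)c(OCc3ccccc3)c2OCc2ccccc2)[C@H](OC(C)=O)[C@H]1OC(=O)c1ccc(cc1)[N+](=O)[O-] | intermediate
13 | (2R,3R,4S)-7,8-bis(benzyloxy)-2-[4-(benzyloxy)phenyl]-6-bromochromane-3,4-diol (3-OH cis and 4-OH trans to the 2-aryl group) | O(Cc1ccccc1)c1ccc(cc1)[C@H]1Oc2c(cc(Br)c(OCc3ccccc3)c2OCc2ccccc2)[C@H](O)[C@H]1O | intermediate
14 | (2R,3S)-7,8-bis(benzyloxy)-2-[4-(benzyloxy)phenyl]-6-bromo-3-hydroxychroman-4-one (3-OH cis to the 2-aryl group) | O(Cc1ccccc1)c1ccc(cc1)[C@H]1Oc2c(cc(Br)c(OCc3ccccc3)c2OCc2ccccc2)C(=O)[C@H]1O | intermediate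
15 | (2R,3R,4R)-7,8-bis(benzyloxy)-2-[4-(benzyloxy)phenyl]-6-bromochromane-3,4-diol (all-cis) | O(Cc1ccccc1)c1ccc(cc1)[C@H]1Oc2c(cc(Br)c(OCc3ccccc3)c2OCc2ccccc2)[C@@H](O)[C@H]1O | intermediate
16 | (2R,3R,4S)-7,8-bis(benzyloxy)-2-[4-(benzyloxy)phenyl]-6-(4,4,5,5-tetramethyl-1,3,2-dioxaborolan-2-yl)chromane-3,4-diol | O(Cc1ccccc1)c1ccc(cc1)[C@H]1Oc2c(cc(B3OC(C)(C)C(C)(C)O3)c(OCc3ccccc3)c2OCc2ccccc2)[C@H](O)[C@H]1O | intermediate
17 | (2R,2'R,3R,3'R,4R,4'S)-7,7',8,8'-tetrakis(benzyloxy)-2,2'-bis[4-(benzyloxy)phenyl]-[6,6'-bichromane]-3,3',4,4'-tetrol | O(Cc1ccccc1)c1ccc(cc1)[C@H]1Oc2c(cc(-c3cc4c(c(OCc5ccccc5)c3OCc3ccccc3)O[C@H](c3ccc(OCc5ccccc5)cc3)[C@H](O)[C@H]4O)c(OCc3ccccc3)c2OCc2ccccc2)[C@@H](O)[C@H]1O | intermediate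
18 | (2R,2'R,3R,3'R,4R,4'S)-2,2'-bis(4-hydroxyphenyl)-[6,6'-bichromane]-3,3',4,4',7,7',8,8'-octol | Oc1ccc([C@H]2Oc3c(cc(-c4cc5c(c(O)c4O)O[C@H](c4ccc(O)cc4)[C@H](O)[C@H]5O)c(O)c3O)[C@@H](O)[C@H]2O)cc1 | target

**Step count and risks**

Total: 14 steps. Longest linear sequence: 12 steps (steps 1, 2, 4–11, 13, 14).

Step 7 (pinacol cyclisation). What may go wrong: poor facial selectivity at C3 relative to the C2 aryl group, fragmentation of an over-reduced α-aryloxy ketyl, or epimerisation of the labile aldehyde before ring closure. A 2,3-cis-3,4-cis diol formed beside 9 would be 15 itself and could enter step 13 directly. Fallback: the route sets out from 8. Low-valent titanium (TiCl3(DME)1.5, Zn–Cu, DME, reflux, slow addition) takes the same two aldehydes through to the alkene by intramolecular McMurry coupling and should give (2S)-7,8-bis(benzyloxy)-2-[4-(benzyloxy)phenyl]-6-bromo-2H-chromene F1 (C2 arrangement of 8 retained; only the descriptor changes). Catalytic OsO4 with NMO (acetone/H2O) then dihydroxylates the C3=C4 bond from the face anti to the C2 aryl group, and the route is rejoined at 9.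

Step 9 (SN2 inversion at C3). What may go wrong: the carbinol is flanked by the C2 aryl group and the C4 acetate, so slow substitution, elimination or acyl migration may compete. Fallback: a redox inversion under hydroxyl direction replaces the substitution; it sets out from 9, one stage earlier, because the C4 hydroxyl must be free. Bu2SnO (MeOH, reflux) should give the 3,4-O-dibutylstannylene acetal of 9 F2, which NBS (CH2Cl2, 4 Å molecular sieves, rt) oxidises at the equatorial C3 oxygen to (2R,4S)-7,8-bis(benzyloxy)-2-[4-(benzyloxy)phenyl]-6-bromo-4-hydroxychroman-3-one F3. Me4NBH(OAc)3 (MeCN/AcOH, −30 °C) binds the C4 hydroxyl and delivers hydride to C3 from the same face (hydroxyl-directed triacetoxyborohydride reduction), which should give the 3,4-trans diol; the route is rejoined at 13.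

Step 4 (Mitsunobu etherification). What may go wrong: slow coupling of a crowded, hydrogen-bonded phenol, and partial ionisation of the benzylic carbinol with erosion of enantiopurity. Fallback: carbenoid O–H insertion replaces the SN2 displacement; it sets out from 3. Commercial methyl [4-(benzyloxy)phenyl]acetate is converted by diazo transfer (4-acetamidobenzenesulfonyl azide, DBU, MeCN) into methyl 2-[4-(benzyloxy)phenyl]-2-diazoacetate F4. Enantioselective insertion into the O–H bond of 3 (PdCl2(PhCN)2, a chiral spiro bis(oxazoline) ligand of the enantiomer that gives the R ether, NaB[3,5-(CF3)2C6H3]4, CHCl3) should give methyl (2R)-2-[4-(benzyloxy)phenyl]-2-[2,3-bis(benzyloxy)-4-bromo-6-formylphenoxy]acetate F5. LiBH4 as in step 5 reduces F5, and the route is rejoined at 7.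

Further compounds
F1 | step 7 | (2S)-7,8-bis(benzyloxy)-2-[4-(benzyloxy)phenyl]-6-bromo-2H-chromene | O(Cc1ccccc1)c1ccc(cc1)[C@H]1Oc2c(cc(Br)c(OCc3ccccc3)c2OCc2ccccc2)C=C1
F2 | step 9 | 3,4-O-dibutylstannylene acetal of 9 | O(Cc1ccccc1)c1ccc(cc1)[C@H]1Oc2c(cc(Br)c(OCc3ccccc3)c2OCc2ccccc2)[C@@H]2O[Sn](CCCC)(CCCC)O[C@H]12
F3 | step 9 | (2R,4S)-7,8-bis(benzyloxy)-2-[4-(benzyloxy)phenyl]-6-bromo-4-hydroxychroman-3-one | O(Cc1ccccc1)c1ccc(cc1)[C@H]1Oc2c(cc(Br)c(OCc3ccccc3)c2OCc2ccccc2)[C@H](O)C1=O
F4 | step 4 | methyl 2-[4-(benzyloxy)phenyl]-2-diazoacetate | COC(=O)C(=[N+]=[N-])c1ccc(OCc2ccccc2)cc1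
F5 | step 4 | methyl (2R)-2-[4-(benzyloxy)phenyl]-2-[2,3-bis(benzyloxy)-4-bromo-6-formylphenoxy]acetate | O=Cc1cc(Br)c(OCc2ccccc2)c(OCc2ccccc2)c1O[C@@H](C(=O)OC)c1ccc(OCc2ccccc2)cc1
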